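**Retrosynthetic overview**
1. Ring numbering used throughout: C1 = stereocentre, C2 = methyl-bearing vinylic carbon, C3 = vinylic CH, C4 and C5 = CH2, C6 = gem-dimethyl carbon. The last disconnection is the ester C–O bond, giving α-linolenic acid 19 and the C20 allylic alcohol 18.
2. One methyl group on C6 is traced back to a formyl group (aldehyde 15), so that C6 becomes the α-carbon and C1 the β-carbon of an aldehyde.
3. Key disconnection: ring bonds C1–C2 and C5–C6 are cut together, giving the acyclic (E)-α-methyl enal 4 (used as its chiral aldimine 6) and the (Z)-alkenylmagnesium reagent 12, nucleophilic at C2 and carrying a leaving group at C5.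
4. Enabling feature: in the 2,6,6-trimethylcyclohex-2-en-1-yl ring, C1 lies between the vinylic carbon C2 of the C2=C3 bond and the quaternary carbon C6. C1=C6 is therefore the terminal isopropylidene unit of farnesol once its (E)-methyl group is oxidised, and C2–C5 is a (Z)-pent-2-ene-2,5-diyl unit.
5. Ring order: the cyclohexene is the only ring and is formed in step 9; enal 4 comes from (2E,6E)-farnesol (all 15 chain carbons and both E-alkenes), reagent 12 from 3-silyloxypropanal 7.

Key step: step 9

Assumption: the sense of induction in step 9 is taken from the chelate model (alkenyl delivery anti to the tert-butyl group of the auxiliary), which calls for the (R)-amino ester 5; it is used as the free base, liberated from its commercial hydrochloride.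

**Step 1**
Reactants: 1 (2E,6E)-farnesol
Product: 2 tert-butyl(diphenyl){[(2E,6E)-3,7,11-trimethyldodeca-2,6,10-trien-1-yl]oxy}silane
Conditions: t-BuPh2SiCl, imidazole, CH2Cl2, 0 °C → rt
Reagents that add atoms: tert-butyl(chloro)diphenylsilane, CC(C)(C)[Si](Cl)(c1ccccc1)c1ccccc1
Why: Silyl ether formation masks the only protic group so that the organomagnesium chemistry of step 9 is tolerated, and no stereocentre is involved.

**Step 2**
Reactants: 2 farnesyl silyl ether
Product: 3 (2E,6E,10E)-12-[(tert-butyldiphenylsilyl)oxy]-2,6,10-trimethyldodeca-2,6,10-trien-1-ol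
Conditions: SeO2 (cat.), t-BuOOH, salicylic acid (cat.), CH2Cl2, 0 °C → rt
Reagents that add atoms: tert-butyl hydroperoxide (terminal oxidant; the oxygen is passed on through SeO2), CC(C)(C)OO
Why: Riley allylic oxidation (ene reaction, then [2,3]-sigmatropic shift) should attack the most electron-rich and least hindered terminal isopropylidene unit at its (E)-methyl group, which fixes the 10E geometry.

**Step 3**
Reactants: 3 allylic alcohol
Product: 4 (2E,6E,10E)-12-[(tert-butyldiphenylsilyl)oxy]-2,6,10-trimethyldodeca-2,6,10-trienal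
Conditions: MnO2, CH2Cl2, rt
Reagents that add atoms: none
Why: Allylic alcohol oxidation with MnO2 should give the conjugated aldehyde without touching the silyl ether or the alkene geometry.

**Step 4**
Reactants: 4 enal; 5 tert-butyl (2R)-2-amino-3,3-dimethylbutanoate (D-tert-leucine tert-butyl ester)
Product: 6 tert-butyl (2R)-2-{[(1E,2E,6E,10E)-12-[(tert-butyldiphenylsilyl)oxy]-2,6,10-trimethyldodeca-2,6,10-trien-1-ylidene]amino}-3,3-dimethylbutanoate
Conditions: MgSO4, CH2Cl2, 0 °C → rt; used crude
Reagents that add atoms: none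
Why: Imine condensation of an aldehyde with a primary amine under neutral dehydrating conditions should give the (E)-aldimine without touching the auxiliary stereocentre.

**Step 5**
Reactants: 7 3-[(tert-butyldimethylsilyl)oxy]propanal
Product: 8 tert-butyl{[(3Z)-4-iodopent-3-en-1-yl]oxy}dimethylsilane
Conditions: EtPPh3 iodide, n-BuLi, THF, 0 °C → rt; iodine, −78 °C; NaN(SiMe3)2, −20 °C; then 7, −78 → −20 °C
Reagents that add atoms: ethyltriphenylphosphonium iodide, CC[P+](c1ccccc1)(c1ccccc1)c1ccccc1.[I-]; iodine, [I][I]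
Why: Stork–Zhao-type Wittig olefination with the α-iodo ylide should place iodine cis to the alkyl chain (Z) through the kinetically favoured cis-oxaphosphetane of a non-stabilised ylide.

**Step 6**
Reactants: 8 silyl ether
Product: 9 (3Z)-4-iodopent-3-en-1-ol
Conditions: p-TsOH·H2O (cat.), MeOH, 0 °C → rt
Reagents that add atoms: none
Why: Acid-catalysed methanolysis cleaves the primary silyl ether and leaves the alkenyl iodide untouched.

**Step 7**
Reactants: 9 iodo alcohol
Product: 10 (2Z)-5-chloro-2-iodopent-2-ene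
Conditions: PPh3, N-chlorosuccinimide, CH2Cl2, 0 °C → rt
Reagents that add atoms: N-chlorosuccinimide, ClN1C(=O)CCC1=O
Why: Appel-type chlorination converts the primary alcohol into the chloride by SN2 displacement of an alkoxyphosphonium ion without affecting the alkene geometry.

**Step 8**
Reactants: 10 chloro iodide
Product: 12 bromo[(2Z)-5-chloropent-2-en-2-yl]magnesium, via alkenyllithium 11 (not isolated)
Conditions: t-BuLi (2 equiv), Et2O, −78 °C; then MgBr2·OEt2, −78 → −40 °C; used as solution
Reagents that add atoms: magnesium bromide, Br[Mg]Br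
Why: Iodine–lithium exchange at the sp2 carbon proceeds with retention of geometry and far faster than any reaction at the primary chloride, and transmetalation gives the Grignard reagent needed for chelate-controlled addition.

**Step 9**
Reactants: 6 chiral aldimine; 12 alkenylmagnesium bromide
Product: 15 (1R,2R)-2-{(3E,7E)-9-[(tert-butyldiphenylsilyl)oxy]-3,7-dimethylnona-3,7-dien-1-yl}-1,3-dimethylcyclohex-3-ene-1-carbaldehyde, via magnesium azaenolate 13 (not isolated), via cyclised aldimine 14 (not isolated)
Conditions: 12 (2 equiv), THF, −55 → −20 °C; then DMPU, −20 → 40 °C; then 10% aq. citric acid, hexane, rt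
Reagents that add atoms: water, O
Why: Reagent 12 binds the imine nitrogen and the ester carbonyl of 6 in a five-membered chelate and transfers its alkenyl carbon (ring C2) through a six-membered cyclic array to the β-carbon (ring C1) of the s-cis azadiene; the bromomagnesium azaenolate 13 then displaces the primary chloride at C5 with its α-carbon (ring C6), and aqueous acid releases aldehyde 15 and the auxiliary. The closest known reaction types are the asymmetric Grignard conjugate addition with C-alkylation of tert-leucine tert-butyl ester aldimines of α,β-disubstituted enals, which builds α-quaternary aldehydes, and the annulation of acceptors with bifunctional ω-chloroalkenyl organometallics (Michael-initiated ring closure). The cyclohexene closes by a 6-exo-tet SN2 alkylation with the azaenolate double bond exocyclic to the new ring, the Z geometry of 12 holding C1 and C4 cis so that C5 can reach C6. C1 is set by the auxiliary, whose tert-butyl group blocks one face of the chelate so that delivery to the si face of the β-carbon should give the C1 configuration of the target; C6 is set by closure through the azaenolate conformer of least A(1,3) strain (formyl trans to the side chain expected) but is of no consequence, because step 10 turns the formyl group into the second methyl group. The step needs 1,4- over 1,2-addition (secured by the hindered chelated aldimine and the magnesium reagent), C- over N-alkylation (N-alkylation would need an eight-membered ring) and ring closure faster than E2 loss of HCl (favoured by the six-membered transition state, DMPU and the iodide carried over from step 8). The other trisubstituted alkenes, the tert-butyl ester and the silyl ether should be inert to the reagent at these temperatures.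

**Step 10**
Reactants: 15 aldehyde
Product: 17 tert-butyl({(2E,6E)-3,7-dimethyl-9-[(1S)-2,6,6-trimethylcyclohex-2-en-1-yl]nona-2,6-dien-1-yl}oxy)diphenylsilane, via tosylhydrazone 16 (not isolated)
Conditions: TsNHNH2, EtOH, rt → 50 °C; then catecholborane, CHCl3, 0 °C → rt; then NaOAc·3H2O, reflux
Reagents that add atoms: none
Why: Caglioti-type tosylhydrazone reduction (hydride addition, then loss of sulfinate and nitrogen) should turn the hindered formyl group into methyl under mild non-basic conditions, which makes C6 the gem-dimethyl carbon and leaves C1 untouched.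

**Step 11**
Reactants: 17 silyl ether
Product: 18 (2E,6E)-3,7-dimethyl-9-[(1S)-2,6,6-trimethylcyclohex-2-en-1-yl]nona-2,6-dien-1-ol
Conditions: Bu4NF, THF, 0 °C → rt
Reagents that add atoms: none
Why: Fluoride-induced desilylation frees the primary allylic alcohol without affecting the alkenes or the stereocentre.

**Step 12**
Reactants: 18 alcohol; 19 α-linolenic acid, (9Z,12Z,15Z)-octadeca-9,12,15-trienoic acid
Product: 20 (2E,6E)-3,7-dimethyl-9-[(1S)-2,6,6-trimethylcyclohex-2-en-1-yl]nona-2,6-dien-1-yl (9Z,12Z,15Z)-octadeca-9,12,15-trienoate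
Conditions: DCC, DMAP (cat.), CH2Cl2, 0 °C → rt, argon, dark
Reagents that add atoms: none
Why: Steglich esterification acylates the primary allylic alcohol under neutral conditions at room temperature, so that neither the skipped Z,Z,Z-triene nor the allylic ester should isomerise.

**Compound list**
1 | (2E,6E)-farnesol, (2E,6E)-3,7,11-trimethyldodeca-2,6,10-trien-1-ol | OC/C=C(\C)CC/C=C(\C)CCC=C(C)C | starting material
2 | tert-butyl(diphenyl){[(2E,6E)-3,7,11-trimethyldodeca-2,6,10-trien-1-yl]oxy}silane | CC(C)(C)[Si](c1ccccc1)(c1ccccc1)OC/C=C(\C)CC/C=C(\C)CCC=C(C)C | intermediate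
3 | (2E,6E,10E)-12-[(tert-butyldiphenylsilyl)oxy]-2,6,10-trimethyldodeca-2,6,10-trien-1-ol | CC(C)(C)[Si](c1ccccc1)(c1ccccc1)OC/C=C(\C)CC/C=C(\C)CC/C=C(\C)CO | intermediate
4 | (2E,6E,10E)-12-[(tert-butyldiphenylsilyl)oxy]-2,6,10-trimethyldodeca-2,6,10-trienal | CC(C)(C)[Si](c1ccccc1)(c1ccccc1)OC/C=C(\C)CC/C=C(\C)CC/C=C(\C)C=O | intermediate
5 | tert-butyl (2R)-2-amino-3,3-dimethylbutanoate | N[C@H](C(C)(C)C)C(=O)OC(C)(C)C | starting material
6 | tert-butyl (2R)-2-{[(1E,2E,6E,10E)-12-[(tert-butyldiphenylsilyl)oxy]-2,6,10-trimethyldodeca-2,6,10-trien-1-ylidene]amino}-3,3-dimethylbutanoate | CC(C)(C)[Si](c1ccccc1)(c1ccccc1)OC/C=C(\C)CC/C=C(\C)CC/C=C(\C)/C=N/[C@H](C(C)(C)C)C(=O)OC(C)(C)C | intermediate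
7 | 3-[(tert-butyldimethylsilyl)oxy]propanal | O=CCCO[Si](C)(C)C(C)(C)C | starting material
8 | tert-butyl{[(3Z)-4-iodopent-3-en-1-yl]oxy}dimethylsilane | I/C(C)=C\CCO[Si](C)(C)C(C)(C)C | intermediate
9 | (3Z)-4-iodopent-3-en-1-ol | I/C(C)=C\CCO | intermediate
10 | (2Z)-5-chloro-2-iodopent-2-ene | I/C(C)=C\CCCl | intermediate
11 | [(2E)-5-chloropent-2-en-2-yl]lithium (lithium cis to the chloroethyl arm; the E descriptor follows from the CIP ranking only) | [Li]/C(C)=C\CCCl | intermediate
12 | bromo[(2Z)-5-chloropent-2-en-2-yl]magnesium | Br[Mg]/C(C)=C\CCCl | intermediate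
13 | bromomagnesium (Z)-azaenolate from 1,4-addition of 12 to 6, with the (2Z)-5-chloropent-2-en-2-yl group on the former β-carbon (new stereocentre R by CIP ranking, spatially the C1 configuration of the target) | CC(C)(C)[Si](c1ccccc1)(c1ccccc1)OC/C=C(\C)CC/C=C(\C)CC[C@@H](/C(C)=C\N([Mg]Br)[C@H](C(C)(C)C)C(=O)OC(C)(C)C)/C(C)=C\CCCl | intermediate
14 | tert-butyl (2R)-2-{(E)-[(1R,2R)-2-{(3E,7E)-9-[(tert-butyldiphenylsilyl)oxy]-3,7-dimethylnona-3,7-dien-1-yl}-1,3-dimethylcyclohex-3-en-1-yl]methylideneamino}-3,3-dimethylbutanoate | CC(C)(C)[Si](c1ccccc1)(c1ccccc1)OC/C=C(\C)CC/C=C(\C)CC[C@@H]1C(C)=CCC[C@@]1(C)/C=N/[C@H](C(C)(C)C)C(=O)OC(C)(C)C | intermediate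
15 | (1R,2R)-2-{(3E,7E)-9-[(tert-butyldiphenylsilyl)oxy]-3,7-dimethylnona-3,7-dien-1-yl}-1,3-dimethylcyclohex-3-ene-1-carbaldehyde (formyl trans to the side chain; the C1 epimer would converge in step 10) | CC(C)(C)[Si](c1ccccc1)(c1ccccc1)OC/C=C(\C)CC/C=C(\C)CC[C@@H]1C(C)=CCC[C@@]1(C)C=O | intermediate
16 | N'-{(E)-[(1R,2R)-2-{(3E,7E)-9-[(tert-butyldiphenylsilyl)oxy]-3,7-dimethylnona-3,7-dien-1-yl}-1,3-dimethylcyclohex-3-en-1-yl]methylidene}-4-methylbenzenesulfonohydrazide | CC(C)(C)[Si](c1ccccc1)(c1ccccc1)OC/C=C(\C)CC/C=C(\C)CC[C@@H]1C(C)=CCC[C@@]1(C)/C=N/NS(=O)(=O)c2ccc(C)cc2 | intermediate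
17 | tert-butyl({(2E,6E)-3,7-dimethyl-9-[(1S)-2,6,6-trimethylcyclohex-2-en-1-yl]nona-2,6-dien-1-yl}oxy)diphenylsilane | CC(C)(C)[Si](c1ccccc1)(c1ccccc1)OC/C=C(\C)CC/C=C(\C)CC[C@@H]1C(C)=CCCC1(C)C | intermediate
18 | (2E,6E)-3,7-dimethyl-9-[(1S)-2,6,6-trimethylcyclohex-2-en-1-yl]nona-2,6-dien-1-ol | OC/C=C(\C)CC/C=C(\C)CC[C@@H]1C(C)=CCCC1(C)C | intermediate
19 | α-linolenic acid, (9Z,12Z,15Z)-octadeca-9,12,15-trienoic acid | CC/C=C\C/C=C\C/C=C\CCCCCCCC(=O)O | starting material
20 | (2E,6E)-3,7-dimethyl-9-[(1S)-2,6,6-trimethylcyclohex-2-en-1-yl]nona-2,6-dien-1-yl (9Z,12Z,15Z)-octadeca-9,12,15-trienoate | CC/C=C\C/C=C\C/C=C\CCCCCCCC(=O)OC/C=C(\C)CC/C=C(\C)CC[C@@H]1C(C)=CCCC1(C)C | target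

**Totals**
Total step count: 12.
Longest linear sequence: 8 steps (1–4 and 9–12 from farnesol; the reagent branch, steps 5–8 and 9–12, is equally long).

**Steps most likely to fail**

Step 9. The chelated bromomagnesium azaenolate 13 may alkylate the primary chloride only slowly, so that E2 loss of HCl or survival of uncyclised material until work-up competes with ring closure. The fallback separates the two bond formations and sets out from azaenolate 13 (formed from 6 and 12 as in step 9). The conjugate addition is quenched at −20 °C with aqueous citric acid, which after imine hydrolysis should give the open-chain chloro aldehyde (3S,6E,10E)-12-[(tert-butyldiphenylsilyl)oxy]-3-[(2Z)-5-chloropent-2-en-2-yl]-2,6,10-trimethyldodeca-6,10-dienal F1 (either epimer at C2). The ring is then closed in a separate flask by 6-exo-tet alkylation of its potassium enolate (KOt-Bu, t-BuOH/THF, 0 °C → rt, NaI optional), which comes back to the route at aldehyde 15.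

Step 10. Condensation or hydride transfer at the formyl group, which sits on a quaternary carbon, may stall, leaving aldehyde or hydrazone. The fallback sets out from 15 and removes the oxygen by displacement instead. NaBH4 in MeOH should give the alcohol [(1R,2R)-2-{(3E,7E)-9-[(tert-butyldiphenylsilyl)oxy]-3,7-dimethylnona-3,7-dien-1-yl}-1,3-dimethylcyclohex-3-en-1-yl]methanol F2. MsCl and Et3N in CH2Cl2 convert it into the mesylate [(1R,2R)-2-{(3E,7E)-9-[(tert-butyldiphenylsilyl)oxy]-3,7-dimethylnona-3,7-dien-1-yl}-1,3-dimethylcyclohex-3-en-1-yl]methyl methanesulfonate F3. LiEt3BH in THF at reflux reduces it to the methyl compound, which comes back to the route at 17.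

Step 2. The allylic oxidation may stop at low conversion, over-oxidise, or attack the internal allylic positions. The fallback sets out from 2 and rebuilds the enal by cleavage and olefination. N-bromosuccinimide in THF/water at 0 °C should give, selectively at the terminal alkene, the bromohydrin (6E,10E)-3-bromo-12-[(tert-butyldiphenylsilyl)oxy]-2,6,10-trimethyldodeca-6,10-dien-2-ol F4 (racemic). K2CO3 in MeOH closes it to the epoxide tert-butyl{[(2E,6E)-9-(3,3-dimethyloxiran-2-yl)-3,7-dimethylnona-2,6-dien-1-yl]oxy}diphenylsilane F5 (racemic). H5IO6 in THF/Et2O at 0 °C cleaves it to the aldehyde (4E,8E)-10-[(tert-butyldiphenylsilyl)oxy]-4,8-dimethyldeca-4,8-dienal F6. Wittig olefination with 2-(triphenylphosphoranylidene)propanal in toluene at 90 °C should give the (E)-enal and comes back to the route at 4, so that steps 2 and 3 are bypassed.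

**Further compounds**
F1 | step 9 | (3S,6E,10E)-12-[(tert-butyldiphenylsilyl)oxy]-3-[(2Z)-5-chloropent-2-en-2-yl]-2,6,10-trimethyldodeca-6,10-dienal (either epimer at C2) | CC(C)(C)[Si](c1ccccc1)(c1ccccc1)OC/C=C(\C)CC/C=C(\C)CC[C@@H](C(C)C=O)/C(C)=C\CCCl
F2 | step 10 | [(1R,2R)-2-{(3E,7E)-9-[(tert-butyldiphenylsilyl)oxy]-3,7-dimethylnona-3,7-dien-1-yl}-1,3-dimethylcyclohex-3-en-1-yl]methanol | CC(C)(C)[Si](c1ccccc1)(c1ccccc1)OC/C=C(\C)CC/C=C(\C)CC[C@@H]1C(C)=CCC[C@@]1(C)CO
F3 | step 10 | [(1R,2R)-2-{(3E,7E)-9-[(tert-butyldiphenylsilyl)oxy]-3,7-dimethylnona-3,7-dien-1-yl}-1,3-dimethylcyclohex-3-en-1-yl]methyl methanesulfonate | CC(C)(C)[Si](c1ccccc1)(c1ccccc1)OC/C=C(\C)CC/C=C(\C)CC[C@@H]1C(C)=CCC[C@@]1(C)COS(C)(=O)=O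
F4 | step 2 | (6E,10E)-3-bromo-12-[(tert-butyldiphenylsilyl)oxy]-2,6,10-trimethyldodeca-6,10-dien-2-ol (racemic) | CC(C)(C)[Si](c1ccccc1)(c1ccccc1)OC/C=C(\C)CC/C=C(\C)CCC(Br)C(C)(C)O
F5 | step 2 | tert-butyl{[(2E,6E)-9-(3,3-dimethyloxiran-2-yl)-3,7-dimethylnona-2,6-dien-1-yl]oxy}diphenylsilane (racemic) | CC(C)(C)[Si](c1ccccc1)(c1ccccc1)OC/C=C(\C)CC/C=C(\C)CCC1OC1(C)C
F6 | step 2 | (4E,8E)-10-[(tert-butyldiphenylsilyl)oxy]-4,8-dimethyldeca-4,8-dienal | CC(C)(C)[Si](c1ccccc1)(c1ccccc1)OC/C=C(\C)CC/C=C(\C)CCC=O
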